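Elemane numbering is used: C10 is the quaternary carbon (β-CH3 = C14, vinyl = C1/C2), then C9, C8 (O-tigloyl), C7 (arm C11(=C13)–C12), C6 (lactone O) and C5 (arm C4(=C3)–C15OOH). Retrosynthesis: the C15 acid comes from the aldehyde, the 12,6-lactone from a temporary 15,6-lactone (lactone switch), the tiglate from the 8β-OH; the cyclohexane is then cut at C7–C8 and at C5–C6.
Enabling feature: C5 and C7 each carry a 1-carboxyvinyl group and each is bonded to an oxygen-bearing ring carbon (C6, C8). Both bonds are therefore the Cγ–C(O) bonds of 2-carboxyallyl/carbonyl additions set head to tail round the ring, a formal [4+2] of fragment A (C5, C10, C9, C8) with fragment B (C6, C7).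
Forward: fragment A (7 steps from 4,4-dimethoxybutan-2-one) carries an allylboronate and a masked C8 aldehyde; fragment B (5 steps from tert-butyl acrylate) carries an aldehyde and a masked allylboron. A one-flask double allylboration joins them and closes the cyclohexane, while the C5 arm forms a temporary γ-lactone on O6.
Endgame: tigloylation of the only free hydroxyl (O8), tert-butyl ester cleavage, reduction of the temporary lactone so that O6 relactonises onto C12, and Pinnick oxidation of C15.
Stereochemistry: C10 from a copper-catalysed enantioselective SN2′ alkynylation; C5/C6 from the catalyst-controlled closed-transition-state allylboration of a (2Z)-allylboronate (anti); C7/C8 from the (2E)-allylboron geometry in the bicyclic closed transition state (7,8-cis, O8 axial), the chair being fixed by the temporary trans-fused lactone.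

Key step: step 13

Assumption: (R)-TRIP is taken to direct the allyl group to the Re face of the C6 aldehyde, by analogy with simple aldehydes; if the sense on this enal proves opposite, (S)-TRIP is used.

Step 1
Reactants: 1 4,4-dimethoxybutan-2-one
Product: 2 ethyl (2E)-5,5-dimethoxy-3-methylpent-2-enoate
Conditions: (EtO)2P(O)CH2CO2Et, NaH, THF, 0 °C → rt; minor (2Z) isomer removed by chromatography
Reagents that add atoms: triethyl phosphonoacetate CCOC(=O)CP(=O)(OCC)OCC
Why: Horner–Wadsworth–Emmons olefination of the methyl ketone with a stabilised phosphonate anion should give mainly the (E)-trisubstituted enoate.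

Step 2
Reactants: 2 ethyl (2E)-5,5-dimethoxy-3-methylpent-2-enoate
Product: 3 (2E)-5,5-dimethoxy-3-methylpent-2-en-1-ol
Conditions: i-Bu2AlH (2.2 equiv), CH2Cl2, −78 °C; aq. potassium sodium tartrate
Reagents that add atoms: none
Why: 1,2-reduction of the enoate by the aluminium hydride at low temperature should give the allylic alcohol without touching the acetal or the alkene geometry.

Step 3
Reactants: 3 (2E)-5,5-dimethoxy-3-methylpent-2-en-1-ol
Product: 4 diethyl (2E)-5,5-dimethoxy-3-methylpent-2-en-1-yl phosphate
Conditions: ClP(O)(OEt)2, Et3N, DMAP (cat.), CH2Cl2, 0 °C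
Reagents that add atoms: diethyl chlorophosphate CCOP(=O)(Cl)OCC
Why: O-phosphorylation of the primary allylic alcohol installs the leaving group needed for copper-catalysed allylic substitution.

Step 4
Reactants: 4 diethyl (2E)-5,5-dimethoxy-3-methylpent-2-en-1-yl phosphate
Product: 5 [(3S)-3-ethenyl-5,5-dimethoxy-3-methylpent-1-yn-1-yl]trimethylsilane
Conditions: Me3SiC≡CH, n-BuLi, THF/hexanes, −78 °C, then i-Bu2AlCl, 0 °C; then 4, chiral sulfonate-bearing imidazolinium salt (carbene precursor, 2.5 mol %), CuCl2·2H2O (5 mol %), THF, −15 °C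
Reagents that add atoms: ethynyltrimethylsilane C#C[Si](C)(C)C
Why: Copper-catalysed enantioselective allylic substitution (SN2′) with an alkynylaluminium reagent should deliver the alkynyl group to the methyl-bearing alkene carbon with loss of phosphate, which creates the quaternary C10 together with its vinyl group; the chiral N-heterocyclic carbene ligand (enantiomer chosen to give S) selects the alkene face.

Step 5
Reactants: 5 [(3S)-3-ethenyl-5,5-dimethoxy-3-methylpent-1-yn-1-yl]trimethylsilane
Product: 6 (3S)-3-ethenyl-5,5-dimethoxy-3-methylpent-1-yne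
Conditions: K2CO3, MeOH, rt
Reagents that add atoms: none
Why: Methoxide-mediated protodesilylation of the alkynylsilane should free the terminal alkyne without affecting the acetal or the quaternary centre.

Step 6
Reactants: 6 (3S)-3-ethenyl-5,5-dimethoxy-3-methylpent-1-yne
Product: 7 methyl (4S)-4-ethenyl-6,6-dimethoxy-4-methylhex-2-ynoate
Conditions: n-BuLi, THF, −78 °C; then ClCO2Me
Reagents that add atoms: methyl chloroformate COC(=O)Cl
Why: C-acylation of the lithium acetylide with a chloroformate is the standard route to an alkynoate.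

Step 7
Reactants: 7 methyl (4S)-4-ethenyl-6,6-dimethoxy-4-methylhex-2-ynoate
Product: 9 methyl (2Z,4S)-4-ethenyl-6,6-dimethoxy-4-methyl-2-[(4,4,5,5-tetramethyl-1,3,2-dioxaborolan-2-yl)methyl]hex-2-enoate (fragment A), via vinylalane 8 (not isolated)
Conditions: i-Bu2AlH, HMPA, THF, 0 °C; then ICH2Bpin, 0 °C → rt
Reagents that add atoms: 2-(iodomethyl)-4,4,5,5-tetramethyl-1,3,2-dioxaborolane ICB1OC(C)(C)C(C)(C)O1
Why: Conjugate syn-hydroalumination of the alkynoate (hydride to C5, aluminium to C4) followed by C-alkylation of the α-alumino enoate with the iodomethylboronate should place C10 cis to the ester and trans to CH2B (2Z), the geometry that later gives the 5,6-anti relationship.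

Step 8
Reactants: 10 tert-butyl acrylate; 11 2-[(tert-butyldimethylsilyl)oxy]acetaldehyde
Product: 12 tert-butyl 4-[(tert-butyldimethylsilyl)oxy]-3-hydroxy-2-methylidenebutanoate (racemic)
Conditions: DABCO, MeOH, rt
Reagents that add atoms: none
Why: Morita–Baylis–Hillman reaction of the acrylate with the aldehyde; the new carbinol centre is racemic and is removed in step 10.

Step 9
Reactants: 12 tert-butyl 4-[(tert-butyldimethylsilyl)oxy]-3-hydroxy-2-methylidenebutanoate
Product: 13 tert-butyl 3-(acetyloxy)-4-[(tert-butyldimethylsilyl)oxy]-2-methylidenebutanoate (racemic)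
Conditions: Ac2O, pyridine, DMAP (cat.), CH2Cl2, 0 °C
Reagents that add atoms: acetic anhydride CC(=O)OC(C)=O
Why: Acetylation turns the secondary allylic alcohol into the leaving group for the allylic borylation.

Step 10
Reactants: 13 tert-butyl 3-(acetyloxy)-4-[(tert-butyldimethylsilyl)oxy]-2-methylidenebutanoate
Product: 14 tert-butyl (2E)-4-[(tert-butyldimethylsilyl)oxy]-2-[(4,4,5,5-tetramethyl-1,3,2-dioxaborolan-2-yl)methyl]but-2-enoate
Conditions: B2pin2, Pd2(dba)3 (2.5 mol %), PhMe, 50 °C
Reagents that add atoms: bis(pinacolato)diboron CC1(C)OB(OC1(C)C)B1OC(C)(C)C(C)(C)O1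
Why: Palladium-catalysed (Miyaura-type) borylation of the allylic acetate through a π-allyl complex should put boron on the unsubstituted terminus and give the thermodynamically preferred (2E)-alkene, in which the CH2O carbon (later C6) is cis to CH2B; this geometry later dictates the 7,8-cis relationship.

Step 11
Reactants: 14 tert-butyl (2E)-4-[(tert-butyldimethylsilyl)oxy]-2-[(4,4,5,5-tetramethyl-1,3,2-dioxaborolan-2-yl)methyl]but-2-enoate
Product: 15 tetrabutylammonium [(2E)-2-(tert-butoxycarbonyl)-4-hydroxybut-2-en-1-yl]trifluoroborate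
Conditions: aq. KHF2, MeOH, 50 °C; then n-Bu4NOH, CH2Cl2/H2O
Reagents that add atoms: potassium hydrogen difluoride F.[F-].[K+]; tetrabutylammonium hydroxide CCCC[N+](CCCC)(CCCC)CCCC.[OH-]
Why: Fluoride exchange converts the pinacol boronate into the trifluoroborate and the same acidic fluoride medium should cleave the silyl ether; tetracoordinate boron can neither add to an aldehyde nor migrate to the oxygen of the aldehyde made next, and the ammonium cation makes the salt soluble in CH2Cl2.

Step 12
Reactants: 15 tetrabutylammonium [(2E)-2-(tert-butoxycarbonyl)-4-hydroxybut-2-en-1-yl]trifluoroborate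
Product: 16 tetrabutylammonium [(2E)-2-(tert-butoxycarbonyl)-4-oxobut-2-en-1-yl]trifluoroborate (fragment B)
Conditions: Dess–Martin periodinane, NaHCO3, CH2Cl2, 0 °C
Reagents that add atoms: none
Why: Dess–Martin oxidation of the primary allylic alcohol, a reagent that organotrifluoroborates tolerate, should give the (E)-enal with the aldehyde cis to CH2B and trans to the ester.

Step 13
Reactants: 9 fragment A (boronate ester acetal); 16 fragment B (aldehyde trifluoroborate)
Product: 20 tert-butyl 8β-hydroxyelema-1,3,11(13)-trien-15,6α-olid-12-oate (5αH 6βH 7αH 10β-CH3), via allylboration borate 17 (not isolated), via lactone trifluoroborate 18 (not isolated), via aldehyde boronic acid 19 (not isolated)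
Conditions: 16 (1.2 equiv), (R)-TRIP (10 mol %), 4 Å MS, PhMe/CH2Cl2, −30 → 40 °C; then MeCN, H2O, Me3SiCl (3.5 equiv), 0 °C → rt; aq. NaHCO3
Reagents that add atoms: water O
Why: Proposed new method: (R)-TRIP activates the pinacol boronate of 9 for addition to the only free aldehyde present (C6 of 16) through a closed six-membered chair transition state, giving borate 17 (C5–C6 bond), which lactonises by 5-exo-trig acyl substitution onto the methyl ester to the temporary γ-lactone 18; Me3SiCl/H2O then strips fluoride from boron and hydrolyses the dimethyl acetal, and in 19 the allylboronic acid adds to the new C8 aldehyde in an intramolecular allylboration (C7–C8 bond, closure of the cyclohexane, 6-exo-trig at the carbonyl). The closest known reaction types are the chiral-phosphoric-acid-catalysed allylboration of aldehydes with pinacol allylboronates, the lactone-forming addition of 2-alkoxycarbonyl allylboronates and the unmasking of allyltrifluoroborates for closed-transition-state carbonyl allylation; their use as a one-flask [4+2] annulation of two bifunctional partners is new. For C5 and C6, the (2Z)-boronate holds C10 trans to CH2B and therefore equatorial in the chair, which gives the 5,6-anti relationship, while the catalyst selects the Re face of the aldehyde and so fixes both centres relative to the existing C10. For C7 and C8, the (2E) geometry (C6 cis to CH2B) puts C6 axial in the boron chair, allylic strain keeps H6 in the plane of the C7=C11 bond, and the trans-fused lactone locks the forming cyclohexane in the chair with C4 and O6 equatorial and the C10 methyl axial, so that C11 becomes equatorial and O8 axial (7αH, 8β-OH). The step needs a fixed order of events, which the substrates secure: in the first stage the aldehyde of 9 is an acetal, the boron of 16 is tetracoordinate and its C7 is deactivated by conjugation with the aldehyde; O6 is tied up as the lactone before the second boron is unmasked, so it cannot bridge to boron (a boron-bridged boat would give the wrong C7/C8 configuration), and the tert-butyl ester keeps O8 from lactonising.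

Step 14
Reactants: 20 tert-butyl 8β-hydroxyelema-1,3,11(13)-trien-15,6α-olid-12-oate
Product: 21 tert-butyl 8β-tigloyloxyelema-1,3,11(13)-trien-15,6α-olid-12-oate
Conditions: tiglic acid, 2,4,6-Cl3C6H2COCl, Et3N, PhMe, rt; then 20, DMAP, 60 °C
Reagents that add atoms: tiglic acid C/C=C(\C)C(=O)O
Why: Yamaguchi esterification should acylate the hindered axial 8β-hydroxyl, the only free hydroxyl since O6 is held in the temporary lactone, and the tert-butyl ester cannot lactonise under these conditions.

Step 15
Reactants: 21 tert-butyl 8β-tigloyloxyelema-1,3,11(13)-trien-15,6α-olid-12-oate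
Product: 22 8β-tigloyloxyelema-1,3,11(13)-trien-15,6α-olid-12-oic acid
Conditions: CF3CO2H, CH2Cl2, 0 °C → rt
Reagents that add atoms: none
Why: Acidolysis of the tert-butyl ester (loss of 2-methylpropene) should free the C12 acid while the γ-lactone, the tiglate and the alkenes stay intact.

Step 16
Reactants: 22 8β-tigloyloxyelema-1,3,11(13)-trien-15,6α-olid-12-oic acid
Product: 25 15-oxo-8β-tigloyloxyelema-1,3,11(13)-trien-12,6α-olide, via lactol acid 23 (not isolated), via hydroxy enal acid 24 (not isolated)
Conditions: i-Bu2AlH (2.1 equiv), CH2Cl2, −78 °C; aq. potassium sodium tartrate; then PPTS (cat.), 4 Å MS, CH2Cl2, rt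
Reagents that add atoms: none
Why: Partial reduction of the strained α-methylene γ-lactone (the acid is protected in the flask as its aluminium carboxylate and the hindered tiglate reacts more slowly) gives lactol 23, whose open hydroxy enal form 24 lactonises under mild acid onto the only carboxyl group (C12); O6 is thereby handed from the temporary C15 lactone to the trans-fused 12,6-lactone with C15 left at the aldehyde level, and no stereocentre is touched.

Step 17
Reactants: 25 15-oxo-8β-tigloyloxyelema-1,3,11(13)-trien-12,6α-olide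
Product: 26 8β-tigloyloxyelema-1,3,11(13)-trien-12,6α-olid-15-oic acid (CNP0256928.1)
Conditions: NaClO2, NaH2PO4, 2-methylbut-2-ene, t-BuOH/H2O, 0 °C → rt
Reagents that add atoms: sodium chlorite [Na+].[O-]Cl=O
Why: Pinnick oxidation should convert the 2-substituted acrolein into the acrylic acid, with the alkene scavenger protecting the vinyl and methylidene groups from hypochlorite.

Compound list
1 | 4,4-dimethoxybutan-2-one | CC(=O)CC(OC)OC | starting material
2 | ethyl (2E)-5,5-dimethoxy-3-methylpent-2-enoate | CCOC(=O)/C=C(\C)CC(OC)OC | intermediate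
3 | (2E)-5,5-dimethoxy-3-methylpent-2-en-1-ol | OC/C=C(\C)CC(OC)OC | intermediate
4 | diethyl (2E)-5,5-dimethoxy-3-methylpent-2-en-1-yl phosphate | CCOP(=O)(OCC)OC/C=C(\C)CC(OC)OC | intermediate
5 | [(3S)-3-ethenyl-5,5-dimethoxy-3-methylpent-1-yn-1-yl]trimethylsilane | C=C[C@](C)(CC(OC)OC)C#C[Si](C)(C)C | intermediate
6 | (3S)-3-ethenyl-5,5-dimethoxy-3-methylpent-1-yne | C=C[C@](C)(CC(OC)OC)C#C | intermediate
7 | methyl (4S)-4-ethenyl-6,6-dimethoxy-4-methylhex-2-ynoate | C=C[C@](C)(CC(OC)OC)C#CC(=O)OC | intermediate
8 | methyl (2E,4S)-2-(diisobutylalumanyl)-4-ethenyl-6,6-dimethoxy-4-methylhex-2-enoate (vinylalane, not isolated) | C=C[C@](C)(CC(OC)OC)/C=C(/[Al](CC(C)C)CC(C)C)C(=O)OC | intermediate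
9 | methyl (2Z,4S)-4-ethenyl-6,6-dimethoxy-4-methyl-2-[(4,4,5,5-tetramethyl-1,3,2-dioxaborolan-2-yl)methyl]hex-2-enoate (fragment A) | C=C[C@](C)(CC(OC)OC)/C=C(/CB1OC(C)(C)C(C)(C)O1)C(=O)OC | intermediate
10 | tert-butyl acrylate | C=CC(=O)OC(C)(C)C | starting material
11 | 2-[(tert-butyldimethylsilyl)oxy]acetaldehyde | CC(C)(C)[Si](C)(C)OCC=O | starting material
12 | tert-butyl 4-[(tert-butyldimethylsilyl)oxy]-3-hydroxy-2-methylidenebutanoate (racemic) | CC(C)(C)[Si](C)(C)OCC(O)C(=C)C(=O)OC(C)(C)C | intermediate
13 | tert-butyl 3-(acetyloxy)-4-[(tert-butyldimethylsilyl)oxy]-2-methylidenebutanoate (racemic) | CC(C)(C)[Si](C)(C)OCC(OC(C)=O)C(=C)C(=O)OC(C)(C)C | intermediate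
14 | tert-butyl (2E)-4-[(tert-butyldimethylsilyl)oxy]-2-[(4,4,5,5-tetramethyl-1,3,2-dioxaborolan-2-yl)methyl]but-2-enoate | CC(C)(C)[Si](C)(C)OC/C=C(\CB1OC(C)(C)C(C)(C)O1)C(=O)OC(C)(C)C | intermediate
15 | tetrabutylammonium [(2E)-2-(tert-butoxycarbonyl)-4-hydroxybut-2-en-1-yl]trifluoroborate | OC/C=C(\C[B-](F)(F)F)C(=O)OC(C)(C)C.CCCC[N+](CCCC)(CCCC)CCCC | intermediate
16 | tetrabutylammonium [(2E)-2-(tert-butoxycarbonyl)-4-oxobut-2-en-1-yl]trifluoroborate (fragment B) | O=C/C=C(\C[B-](F)(F)F)C(=O)OC(C)(C)C.CCCC[N+](CCCC)(CCCC)CCCC | intermediate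
17 | 5,6-anti allylboration adduct: O6 pinacol borate with methyl ester, dimethyl acetal and trifluoroborate intact (not isolated) | C=C[C@](C)(CC(OC)OC)[C@H](C(=C)C(=O)OC)[C@@H](OB1OC(C)(C)C(C)(C)O1)/C=C(\C[B-](F)(F)F)C(=O)OC(C)(C)C.CCCC[N+](CCCC)(CCCC)CCCC | intermediate
18 | trans-4,5-disubstituted 3-methylidene γ-lactone (O6–C15) carrying the dimethyl acetal and the (E)-allyl trifluoroborate (not isolated) | C=C[C@](C)(CC(OC)OC)[C@H]1[C@H](/C=C(\C[B-](F)(F)F)C(=O)OC(C)(C)C)OC(=O)C1=C.CCCC[N+](CCCC)(CCCC)CCCC | intermediate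
19 | the same lactone with free C8 aldehyde and (E)-allylboronic acid (not isolated) | C=C[C@](C)(CC=O)[C@H]1[C@H](/C=C(\CB(O)O)C(=O)OC(C)(C)C)OC(=O)C1=C | intermediate
20 | tert-butyl 8β-hydroxyelema-1,3,11(13)-trien-15,6α-olid-12-oate | C=C[C@]1(C)C[C@@H](O)[C@@H](C(=C)C(=O)OC(C)(C)C)[C@@H]2OC(=O)C(=C)[C@@H]12 | intermediate
21 | tert-butyl 8β-tigloyloxyelema-1,3,11(13)-trien-15,6α-olid-12-oate | C=C[C@]1(C)C[C@@H](OC(=O)/C(C)=C/C)[C@@H](C(=C)C(=O)OC(C)(C)C)[C@@H]2OC(=O)C(=C)[C@@H]12 | intermediate
22 | 8β-tigloyloxyelema-1,3,11(13)-trien-15,6α-olid-12-oic acid | C=C[C@]1(C)C[C@@H](OC(=O)/C(C)=C/C)[C@@H](C(=C)C(=O)O)[C@@H]2OC(=O)C(=C)[C@@H]12 | intermediate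
23 | 15-hydroxy-15,6α-epoxy (lactol) 8β-tigloyloxyelema-1,3,11(13)-trien-12-oic acid, anomers (not isolated) | C=C[C@]1(C)C[C@@H](OC(=O)/C(C)=C/C)[C@@H](C(=C)C(=O)O)[C@@H]2OC(O)C(=C)[C@@H]12 | intermediate
24 | 6α-hydroxy-15-oxo-8β-tigloyloxyelema-1,3,11(13)-trien-12-oic acid (not isolated) | C=C[C@]1(C)C[C@@H](OC(=O)/C(C)=C/C)[C@@H](C(=C)C(=O)O)[C@H](O)[C@H]1C(=C)C=O | intermediate
25 | 15-oxo-8β-tigloyloxyelema-1,3,11(13)-trien-12,6α-olide | C=C[C@]1(C)C[C@@H](OC(=O)/C(C)=C/C)[C@H]2C(=C)C(=O)O[C@@H]2[C@H]1C(=C)C=O | intermediate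
26 | 8β-tigloyloxyelema-1,3,11(13)-trien-12,6α-olid-15-oic acid (CNP0256928.1) | C=C[C@]1(C)C[C@@H](OC(=O)/C(C)=C/C)[C@H]2C(=C)C(=O)O[C@@H]2[C@H]1C(=C)C(=O)O | target

Total step count: 17. Longest linear sequence: 12 steps (steps 1–7 and 13–17).

Steps most likely to fail

Step 13. The first allylboration may be too slow with the hindered, ester-deactivated boronate. The lactonisation may lag, so that O6 captures the unmasked boron. The ring closure may leak through a boat transition state, which would erode the configuration at C8. Fallback (sets out from 13 and 9, returns at 20), in which the second allylboron is installed only after the fragments are joined: DABCO-mediated 1,3-transposition of 13 should give the primary acetate tert-butyl (2E)-2-(acetoxymethyl)-4-[(tert-butyldimethylsilyl)oxy]but-2-enoate F1. Desilylation (HF·pyridine) gives tert-butyl (2E)-2-(acetoxymethyl)-4-hydroxybut-2-enoate F2, and Dess–Martin oxidation gives tert-butyl (2E)-2-(acetoxymethyl)-4-oxobut-2-enoate F3. Allylboration of F3 with 9, catalysed by (R)-TRIP or Sc(OTf)3, with lactonisation in the flask gives the isolable lactone acetate F4, at which stage diastereomers from the first bond formation can be separated. Borylation of its allylic acetate (Pd2(dba)3, B2pin2) gives the lactone allylboronate F5. Acetal hydrolysis (LiBF4, wet MeCN) gives the lactone aldehyde boronate F6, which should close to 20 by thermal intramolecular allylboration through the same bicyclic chair transition state.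

Step 16. The aluminium hydride may also attack the tigloyl ester, and the α-methylene lactol may dehydrate toward a furan or stall before relactonising. Fallback (sets out from 20, returns at 25), in which the reduction is done before the tiglate exists: i-Bu2AlH at −78 °C on 20 should give the lactol tert-butyl 8β,15-dihydroxy-15,6α-epoxyelema-1,3,11(13)-trien-12-oate F7. PPTS in MeOH gives the cyclic methyl acetal F8, which keeps O6 protected. Yamaguchi tigloylation of O8 gives the tiglate acetal F9. Me3SiOTf/2,6-lutidine (tert-butyl ester cleavage) followed by aqueous acetic acid (acetal hydrolysis and lactonisation onto C12) should give 25.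

Step 7. Alkylation of the hindered α-alumino enoate may be inefficient, or geometry may be lost through the allenoate form. Fallback (sets out from 7, returns at 9): syn-hydrostannation (Bu3SnH, Pd(PPh3)4 cat.) should give methyl (2E,4S)-4-ethenyl-6,6-dimethoxy-4-methyl-2-(tributylstannyl)hex-2-enoate F10. Iododestannylation (I2, CH2Cl2, 0 °C) gives methyl (2E,4S)-4-ethenyl-2-iodo-6,6-dimethoxy-4-methylhex-2-enoate F11. Negishi coupling with IZnCH2Bpin (Pd(PPh3)4 cat.) should give 9 with retention of the alkene geometry.

Further compounds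
F1 | step 13 | tert-butyl (2E)-2-(acetoxymethyl)-4-[(tert-butyldimethylsilyl)oxy]but-2-enoate | CC(C)(C)[Si](C)(C)OC/C=C(\COC(C)=O)C(=O)OC(C)(C)C
F2 | step 13 | tert-butyl (2E)-2-(acetoxymethyl)-4-hydroxybut-2-enoate | OC/C=C(\COC(C)=O)C(=O)OC(C)(C)C
F3 | step 13 | tert-butyl (2E)-2-(acetoxymethyl)-4-oxobut-2-enoate | O=C/C=C(\COC(C)=O)C(=O)OC(C)(C)C
F4 | step 13 | lactone acetate (analogue of 18 with CH2OAc in place of the trifluoroborate) | C=C[C@](C)(CC(OC)OC)[C@H]1[C@H](/C=C(\COC(C)=O)C(=O)OC(C)(C)C)OC(=O)C1=C
F5 | step 13 | lactone allylboronate (pinacol ester) | C=C[C@](C)(CC(OC)OC)[C@H]1[C@H](/C=C(\CB2OC(C)(C)C(C)(C)O2)C(=O)OC(C)(C)C)OC(=O)C1=C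
F6 | step 13 | lactone aldehyde boronate | C=C[C@](C)(CC=O)[C@H]1[C@H](/C=C(\CB2OC(C)(C)C(C)(C)O2)C(=O)OC(C)(C)C)OC(=O)C1=C
F7 | step 16 | tert-butyl 8β,15-dihydroxy-15,6α-epoxyelema-1,3,11(13)-trien-12-oate (lactol, anomers) | C=C[C@]1(C)C[C@@H](O)[C@@H](C(=C)C(=O)OC(C)(C)C)[C@@H]2OC(O)C(=C)[C@@H]12
F8 | step 16 | tert-butyl 8β-hydroxy-15-methoxy-15,6α-epoxyelema-1,3,11(13)-trien-12-oate (cyclic methyl acetal, anomers) | C=C[C@]1(C)C[C@@H](O)[C@@H](C(=C)C(=O)OC(C)(C)C)[C@@H]2OC(OC)C(=C)[C@@H]12
F9 | step 16 | tert-butyl 15-methoxy-8β-tigloyloxy-15,6α-epoxyelema-1,3,11(13)-trien-12-oate (tiglate acetal, anomers) | C=C[C@]1(C)C[C@@H](OC(=O)/C(C)=C/C)[C@@H](C(=C)C(=O)OC(C)(C)C)[C@@H]2OC(OC)C(=C)[C@@H]12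
F10 | step 7 | methyl (2E,4S)-4-ethenyl-6,6-dimethoxy-4-methyl-2-(tributylstannyl)hex-2-enoate | C=C[C@](C)(CC(OC)OC)/C=C(/[Sn](CCCC)(CCCC)CCCC)C(=O)OC
F11 | step 7 | methyl (2E,4S)-4-ethenyl-2-iodo-6,6-dimethoxy-4-methylhex-2-enoate | C=C[C@](C)(CC(OC)OC)/C=C(/I)C(=O)OC
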